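**Retrosynthetic overview**
1. The benzene ring B (C3a, C4, C5, C6, C7, C7a of the 2,2-dimethylindane; only C7 bears H) is the feature the plan rests on: the C4 CH2O arm and the C5 CH2CH2 arm can be joined through one oxygen as an isochroman (ring C), and C6 can be an ester.
2. Ring B then maps onto a cyclopentene (C3a=C7a) carrying a dihydropyranyl arm (C4=C5) and an acrylate arm (C7=C6), one bond (C5–C6) short of the ring: Heck coupling makes C7a–C7, thermal 6π-electrocyclisation makes C5–C6, and dehydrogenation gives the arene.
3. The bromodiene comes from a triflate-selective Suzuki coupling (C3a–C4) of 2-bromo-4,4-dimethylcyclopentenyl triflate with a dihydropyranyl boronate; the triflate comes from 3,3-dimethylcyclopentanone.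
4. Endgame: the C6 ester is taken to CH2Cl, the isochroman OCH2 is oxidised to the lactone, the lactone is opened to ArCOCl plus CH2CH2Cl, the acid chloride is reduced and acetylated, and butanoate finally displaces the benzylic chloride.
5. Ring order: ring A (cyclopentane) and ring C (pyran) are purchased; ring B is formed last, between them.

Key step: step 5

Remark: the carbocyclic core is numbered as an indane (C1, C2 = CMe2, C3, C3a, C4 to C7, C7a) in every compound, open-chain precursors included. The target is achiral; the two stereocentres of 9 are transient and 9 is racemic.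

**Step 1**
Reactants: 1 3,3-dimethylcyclopentanone
Product: 2 [(4,4-dimethylcyclopent-1-en-1-yl)oxy]trimethylsilane
Conditions: LiN(iPr)2 (commercial solution), Me3SiCl, THF, −78 °C
Reagents that add atoms: chlorotrimethylsilane, C[Si](C)(C)Cl
Why: Kinetic deprotonation by the bulky amide base takes the α-CH2 remote from the quaternary carbon and the enolate is trapped on oxygen (regioselective silyl enol ether formation).

**Step 2**
Reactants: 2 [(4,4-dimethylcyclopent-1-en-1-yl)oxy]trimethylsilane
Product: 3 racemic 2-bromo-4,4-dimethylcyclopentan-1-one
Conditions: NBS, THF, −78 to 0 °C; aq. NaHCO3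
Reagents that add atoms: N-bromosuccinimide, O=C1CCC(=O)N1Br
Why: Electrophilic bromination of a silyl enol ether puts bromine only on the former enol carbon, so the α-bromoketone should form regiospecifically; its stereocentre is removed in step 3.

**Step 3**
Reactants: 3 racemic 2-bromo-4,4-dimethylcyclopentan-1-one
Product: 4 2-bromo-4,4-dimethylcyclopent-1-en-1-yl trifluoromethanesulfonate
Conditions: Tf2O, 2,6-di-tert-butyl-4-methylpyridine, CH2Cl2, 0 °C to rt
Reagents that add atoms: trifluoromethanesulfonic anhydride, O=S(=O)(OS(=O)(=O)C(F)(F)F)C(F)(F)F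
Why: O-triflation followed by loss of the more acidic proton on the bromine-bearing carbon (the other α-CH2 is neopentyl and less acidic) should give the tetrasubstituted 2-bromoenol triflate (enol triflate formation).

**Step 4**
Reactants: 4 2-bromo-4,4-dimethylcyclopent-1-en-1-yl trifluoromethanesulfonate; 5 2-(5,6-dihydro-2H-pyran-3-yl)-4,4,5,5-tetramethyl-1,3,2-dioxaborolane
Product: 6 5-(2-bromo-4,4-dimethylcyclopent-1-en-1-yl)-3,6-dihydro-2H-pyran
Conditions: Pd(PPh3)4 (5 mol%), aq. K3PO4, 1,4-dioxane, 55 °C, 1.0 equiv of 5
Reagents that add atoms: none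
Why: Suzuki–Miyaura coupling in which Pd(PPh3)4 adds oxidatively to the alkenyl triflate much faster than to the alkenyl bromide, so with one equivalent of boronate only the C–O bond is replaced and the bromide is kept for step 5.

**Step 5**
Reactants: 6 5-(2-bromo-4,4-dimethylcyclopent-1-en-1-yl)-3,6-dihydro-2H-pyran; 7 methyl acrylate
Product: 9 racemic cis-5,6-dihydroarene methyl ester (cyclohexa-1,3-diene with C7=C7a and C3a=C4; C5–H and C6–H cis), via (E)-triene ester 8 (not isolated)
Conditions: Pd(OAc)2 (5 mol%), PPh3 (12 mol%), NEt3, DMF, 90 °C; excess acrylate stripped, then 150 °C (sealed vessel)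
Reagents that add atoms: none
Why: Zerovalent palladium formed from Pd(OAc)2 and PPh3 inserts into the C–Br bond of 6, the alkenylpalladium bromide adds across the acrylate with carbon going to the CH2 terminus, and syn β-hydride elimination releases the (E)-acrylate 8, forming C7a–C7 (Heck reaction). The closest known reaction type is the domino Heck coupling and 6π-electrocyclisation of 2-bromo-1,3-dienes made from 2-bromocycloalkenyl triflates. On further heating 8, whose central C7a=C3a bond is held cis by the cyclopentene, closes the six-membered carbocycle by thermal disrotatory 6π-electrocyclisation, forming C5–C6. The two new stereocentres are set relative to each other by orbital symmetry: the ester is the outside group of the E-acrylate terminus and the ring CH2 is the outside group of the dihydropyran terminus, so disrotation places C5–H and C6–H cis, and both centres are erased in step 6. The selectivity needed is linear insertion, secured by the electron-poor acrylate, which puts H on C7 and CO2Me on C6. Excess acrylate is removed before the hot phase so that the product diene is not consumed in a Diels–Alder reaction.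

**Step 6**
Reactants: 9 racemic cis-5,6-dihydroarene methyl ester
Product: 10 arene methyl ester (2,2-dimethylindane with C4–CH2–O–CH2–CH2–C5 isochroman ring and CO2Me at C6)
Conditions: DDQ (1.1 equiv), toluene, rt
Reagents that add atoms: none
Why: Quinone dehydrogenation: DDQ removes an allylic hydride and then a proton, so 9 and any double-bond isomer of it converge on the arene, while the ester-deactivated ring protects the benzylic ether CH2 from further hydride abstraction.

**Step 7**
Reactants: 10 arene methyl ester
Product: 11 C6 benzylic alcohol (isochroman intact)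
Conditions: LiAlH4, THF, 0 °C
Reagents that add atoms: none
Why: Hydride reduction of the aryl methyl ester to the primary alcohol; the cyclic ether is inert.

**Step 8**
Reactants: 11 C6 benzylic alcohol
Product: 12 C6 benzylic chloride (isochroman intact)
Conditions: SOCl2, DMF (cat.), CH2Cl2, 0 °C to rt
Reagents that add atoms: thionyl chloride, O=S(Cl)Cl
Why: Deoxychlorination through the chlorosulfite; the chloride is chosen because a benzylic ester or ether at C6 would itself be cleaved under the Lewis-acidic chloride conditions of step 10, whereas the chloride is inert to them.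

**Step 9**
Reactants: 12 C6 benzylic chloride
Product: 13 lactone (isochroman-1-one type: C4–C(=O)–O–CH2–CH2–C5; CH2Cl at C6)
Conditions: [C5H5NH][CrO3Cl] (pyridinium chlorochromate, 4 equiv), 4 Å molecular sieves, CH2Cl2, reflux
Reagents that add atoms: pyridinium chlorochromate [C5H5NH][CrO3Cl], c1cc[nH+]cc1.[O-][Cr](=O)(=O)Cl
Why: Chromate oxidation of a benzylic ether methylene to the lactone, as known for isochroman; only this CH2 is both benzylic and α to oxygen, so the other benzylic positions should be spared.

**Step 10**
Reactants: 13 lactone
Product: 14 acid chloride (C4 COCl, C5 CH2CH2Cl, C6 CH2Cl)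
Conditions: SOCl2 (neat), ZnCl2 (10 mol%), 75 °C; volatiles removed, used crude
Reagents that add atoms: thionyl chloride, O=S(Cl)Cl
Why: Lactone to ω-chloroacyl chloride opening: ZnCl2 activates the carbonyl, chloride attacks the primary O–CH2 carbon by SN2 and SOCl2 turns the carboxylate into the acid chloride, which places chlorine on the ethyl terminus; C7–H, para to the acyl group and flanked by two substituents, is deactivated toward Friedel–Crafts attack.

**Step 11**
Reactants: 14 acid chloride
Product: 15 C4 benzylic alcohol (C5 CH2CH2Cl, C6 CH2Cl)
Conditions: NaBH4, THF/DMF, −10 to 0 °C; cold dilute aq. HCl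
Reagents that add atoms: none
Why: Chemoselective hydride reduction of an aroyl chloride, far faster at 0 °C than attack on the benzylic or primary alkyl chloride; the acidic quench prevents the alkoxide from closing back onto the chloroethyl arm.

**Step 12**
Reactants: 15 C4 benzylic alcohol
Product: 16 C4 acetoxymethyl compound (C5 CH2CH2Cl, C6 CH2Cl)
Conditions: Ac2O, iPr2NEt, DMAP (cat.), CH2Cl2, 0 °C
Reagents that add atoms: acetic anhydride, CC(=O)OC(C)=O
Why: DMAP-catalysed esterification of the primary alcohol; the non-nucleophilic amine base avoids quaternisation by the benzylic chloride.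

**Step 13**
Reactants: 16 C4 acetoxymethyl compound
Product: 17 target, [4-(acetoxymethyl)-5-(2-chloroethyl)-2,2-dimethyl-2,3-dihydro-1H-inden-6-yl]methyl butanoate
Conditions: NaO2CCH2CH2CH3 (1.5 equiv), DMF, 50 °C
Reagents that add atoms: sodium butanoate, CCCC(=O)[O-].[Na+]
Why: Carboxylate alkylation by SN2 at the benzylic chloride, which reacts far faster than the unactivated primary chloride of the C5 arm; the acetate is inert to a carboxylate nucleophile.

**Compound list**
1 | 3,3-dimethylcyclopentanone | CC1(C)CCC(=O)C1 | starting material
2 | [(4,4-dimethylcyclopent-1-en-1-yl)oxy]trimethylsilane | C[Si](C)(C)OC1=CCC(C)(C)C1 | intermediate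
3 | 2-bromo-4,4-dimethylcyclopentan-1-one (racemic) | O=C1CC(C)(C)CC1Br | intermediate
4 | 2-bromo-4,4-dimethylcyclopent-1-en-1-yl trifluoromethanesulfonate | O=S(=O)(OC1=C(Br)CC(C)(C)C1)C(F)(F)F | intermediate
5 | 2-(5,6-dihydro-2H-pyran-3-yl)-4,4,5,5-tetramethyl-1,3,2-dioxaborolane | CC1(C)OB(OC1(C)C)C1=CCCOC1 | starting material
6 | 5-(2-bromo-4,4-dimethylcyclopent-1-en-1-yl)-3,6-dihydro-2H-pyran | BrC1=C(C2=CCCOC2)CC(C)(C)C1 | intermediate
7 | methyl acrylate | C=CC(=O)OC | starting material
8 | methyl (E)-3-[2-(5,6-dihydro-2H-pyran-3-yl)-4,4-dimethylcyclopent-1-en-1-yl]acrylate (triene, not isolated) | COC(=O)/C=C/C1=C(C2=CCCOC2)CC(C)(C)C1 | intermediate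
9 | racemic cis-5,6-dihydroarene methyl ester (cyclohexa-1,3-diene, C5–H and C6–H cis; one enantiomer drawn) | COC(=O)[C@H]1C=C2CC(C)(C)CC2=C3COCC[C@@H]13 | intermediate
10 | arene methyl ester (indane-fused isochroman, CO2Me at C6) | COC(=O)c1cc2CC(C)(C)Cc2c2COCCc12 | intermediate
11 | C6 hydroxymethyl arene (indane-fused isochroman) | OCc1cc2CC(C)(C)Cc2c2COCCc12 | intermediate
12 | C6 chloromethyl arene (indane-fused isochroman) | ClCc1cc2CC(C)(C)Cc2c2COCCc12 | intermediate
13 | C6 chloromethyl lactone (indane-fused isochroman-1-one) | ClCc1cc2CC(C)(C)Cc2c2C(=O)OCCc12 | intermediate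
14 | 5-(2-chloroethyl)-6-(chloromethyl)-2,2-dimethylindane-4-carbonyl chloride | ClCc1cc2CC(C)(C)Cc2c(C(Cl)=O)c1CCCl | intermediate
15 | [5-(2-chloroethyl)-6-(chloromethyl)-2,2-dimethylindan-4-yl]methanol | ClCc1cc2CC(C)(C)Cc2c(CO)c1CCCl | intermediate
16 | [5-(2-chloroethyl)-6-(chloromethyl)-2,2-dimethylindan-4-yl]methyl acetate | ClCc1cc2CC(C)(C)Cc2c(COC(C)=O)c1CCCl | intermediate
17 | [4-(acetoxymethyl)-5-(2-chloroethyl)-2,2-dimethylindan-6-yl]methyl butanoate | CCCC(=O)OCc1cc2c(c(COC(C)=O)c1CCCl)CC(C)(C)C2 | target

**Step count**
Total: 13 steps. Longest linear sequence: 13 steps, from 1 (5 and 7 are purchased).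

**Steps most likely to fail**

Step 5. Oxidative addition and insertion at the hindered tetrasubstituted bromoalkene may be slow, so that debromination competes. The cyclopentene holds the triene termini further apart than a cyclohexene would, so ring closure may be incomplete at a temperature where hydrogen shifts or polymerisation set in. Fallback, setting out from 6 and returning at 11: Sonogashira coupling of 6 with tert-butyldimethyl(prop-2-yn-1-yloxy)silane (PdCl2(PPh3)2, CuI, NEt3, 60 °C) would give the dienyne silyl ether F1. PtCl2 in toluene at 80 °C would then effect a 6-endo-dig cycloaromatisation, in which the C4=C5 alkene attacks the metal-activated alkyne at the carbon bearing CH2OSi, giving the arene silyl ether F2 with no dihydro stage. Bu4NF in THF would release alcohol 11.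

Step 10. Chloride attack at the lactone O–CH2 may be sluggish under Lewis-acid activation, and at the temperature needed the benzylic chloride may ionise and alkylate another molecule. Fallback, setting out from 13 and returning at 15: aminolysis with MeNH(OMe)·HCl and iPrMgCl in THF at −20 °C, quenched cold, would give the hydroxy Weinreb amide F3. Appel-type chlorination (PPh3, N-chlorosuccinimide, CH2Cl2, 0 °C) would give the chloroethyl Weinreb amide F4. Reduction with iBu2AlH at −78 °C would give the aldehyde F5, and NaBH4 in MeOH at 0 °C would give 15.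

Step 9. The chromium oxidant may attack the other benzylic CH2 groups (indane C1 and C3, the C5 arm) as well, or conversion may stall on the hindered pentasubstituted ring. Fallback, setting out from 12 and returning at 13: hydride abstraction with DDQ in wet CH2Cl2, which is specific for the CH2 that gives an oxygen-stabilised cation, would give the racemic lactol F6. Oxidation with catalytic TEMPO and PhI(OAc)2 would give lactone 13.

**Further compounds**
F1 | step 5 | tert-butyl{[3-(2-(5,6-dihydro-2H-pyran-3-yl)-4,4-dimethylcyclopent-1-en-1-yl)prop-2-yn-1-yl]oxy}dimethylsilane (dienyne silyl ether) | CC1(C)CC(C#CCO[Si](C)(C)C(C)(C)C)=C(C2=CCCOC2)C1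
F2 | step 5 | tert-butyldimethylsilyl ether of alcohol 11 (arene silyl ether) | CC(C)(C)[Si](C)(C)OCc1cc2CC(C)(C)Cc2c2COCCc12
F3 | step 10 | 6-(chloromethyl)-5-(2-hydroxyethyl)-N-methoxy-N,2,2-trimethylindane-4-carboxamide (hydroxy Weinreb amide) | CON(C)C(=O)c1c2CC(C)(C)Cc2cc(CCl)c1CCO
F4 | step 10 | 5-(2-chloroethyl)-6-(chloromethyl)-N-methoxy-N,2,2-trimethylindane-4-carboxamide (chloroethyl Weinreb amide) | CON(C)C(=O)c1c2CC(C)(C)Cc2cc(CCl)c1CCCl
F5 | step 10 | 5-(2-chloroethyl)-6-(chloromethyl)-2,2-dimethylindane-4-carbaldehyde | O=Cc1c2CC(C)(C)Cc2cc(CCl)c1CCCl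
F6 | step 9 | racemic lactol (1-hydroxyisochroman form of 12) | OC1OCCc2c(CCl)cc3CC(C)(C)Cc3c12
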